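All runs stem from a simulated flask for substances that don't exist; scatter was added.

Counted by the starting material in them, starting material, activated form, ring, open dimer and side product add up to the charge at every moment in a closed flask. Ring is therefore the charge minus what still waits and minus what has gone to open dimer or side product.

| setting | zeta | gamma | theta | epsilon | red | teal | ochre | blue | green | grey |
|---|---|---|---|---|---|---|---|---|---|---|
| starting material | 0.028 M | 0.10 M | 0.44 M | 0.090 M | 0.025 M | 0.050 M | 0.090 M | 0.025 M | 0.25 M | 0.40 M |
| activator | 0.135 M | 0.135 M | 0.135 M | 0.10 M | 0.0300 M | 0.500 M | 0.135 M | 0.0600 M | 0.500 M | 0.100 M |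
| temperature | −8 °C | 31 °C | −8 °C | 31 °C | −25 °C | 5 °C | 5 °C | 45 °C | −10 °C | 5 °C |
| remark | run made earlier | run made earlier | run made earlier | run made earlier |  |  |  |  |  |  |
| time |  |  |  |  | 15 h | 15 h | 15 h | 15 h | 15 h | 15 h |

| run | time / h | ring / % |
|---|---|---|
| zeta | 4.00 | 24.4 |
| zeta | 10.0 | 53.2 |
| zeta | 20.0 | 78.6 |
| zeta | 30.0 | 89.8 |
| gamma | 0.500 | 87.4 |
| gamma | 1.33 | 86.5 |
| gamma | 3.00 | 86.7 |
| gamma | 4.00 | 86.8 |
| theta | 4.00 | 2.9 |
| theta | 10.0 | 3.1 |
| theta | 20.0 | 1.6 |
| theta | 30.0 | 1.2 |
| epsilon | 0.333 | 81.2 |
| epsilon | 0.833 | 83.0 |
| epsilon | 1.50 | 85.2 |
| epsilon | 4.00 | 83.6 |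

(readings scatter by 0.5 percentage points)

- a species is counted by the starting material in it: one open dimer or side product counts as two
- the numbers in the tables scatter by 0.5 percentage points (one standard deviation)
- candidate steps: starting material + activator -> activated form; activated form -> ring; starting material + activated form -> open dimer; starting material + ring -> side product

1. all flasks from highest to lowest amount of ring, in percent of the starting material charged, at 15 h (red / teal / ochre / blue / green / grey)
2. the same order at 2.5 d (red / teal / ochre / blue / green / grey)
3. the amount of ring, in percent of the starting material charged of the flask you put first, at 15 h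
4. the amount of ring, in percent of the starting material charged of the flask you put last, at 15 h

Turn the question round: what would have to be true for teal, with the highest [activator]/[starting material] at 10.0, to hold little ring at 15 h? One way is diversion of the charge: theta, at a ratio of 0.307, shows 1.2% of ring at 30.0 h, and teal stands far from that ratio. The other way is that the charge still waits as activated form.

Suppose activation is quick and closure is the rate-limiting step. Taking the charge as zeta's ceiling, the missing ring between 10.0 h and 30.0 h gives a closure constant of 0.0762 h⁻¹ at −8 °C. Epsilon levels off near 83.9%, and its first reading lies 2.7 percentage points below that. This gap is a rough reading against a scatter of 0.5 points, but it gives 10.3 h⁻¹ at 31 °C. The two constants give an activation energy of 84.3 kJ mol⁻¹, so teal's constant at 5 °C is 0.455 h⁻¹.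

Over 15 h that makes 6.83. This is the closure count, the closure constant multiplied by the time, and on that supposition e to the minus count is the share of activated form still waiting. On this second way, a count of 0.693 leaves half waiting. Teal stands 9.85 times above that, with 0.108% waiting, so this reckoning finds neither way open to teal and puts it first.

The forecast also puts teal first: it gives teal > blue > ochre > green > red > grey at 15 h, teal > blue > green > ochre > red > grey at 2.5 d, 97% for the first flask and 1% for the last, on the ground that “Plateau yields therefore depend on the activator excess”.

The flasks give teal > blue > ochre > green > red > grey at 15 h and teal > blue > green > ochre > red > grey at 2.5 d, the forecast's orders, with 98.9% in teal and 0.427% in grey at 15 h.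

    starting material + activator → activated form (k = 1.20 M⁻¹ min⁻¹, Ea = 59.0 kJ mol⁻¹)
    activated form → ring (k = 0.00870 min⁻¹, Ea = 87.0 kJ mol⁻¹)
    starting material + activated form → open dimer (k = 0.120 M⁻¹ min⁻¹, Ea = 66.0 kJ mol⁻¹)
    starting material + ring → side product (k = 0.0140 M⁻¹ min⁻¹, Ea = 65.0 kJ mol⁻¹)
    (constants at 5 °C)

Teal holds 0.0400% of activated form at 15.0 h, against the 0.108% reckoned from its count of 6.83. A repeat of teal at −20 °C, with the same amounts and time, has a closure constant of 0.0124 h⁻¹ by the same reckoning. Its count is then 0.186, below 0.693, and the count puts ring at 17.0%. That flask holds 82.4% as activated form and 16.8% as ring at 15.0 h.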